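We start from amounts: Z is the limiting reagent in the theta run, with 0.120 M of Z against 0.180 M of X, yet its last reading holds 0.0456 M of G.

| flask | Z | X | time |
|---|---|---|---|
| theta | 0.120 M | 0.180 M |  |
| delta | 0.0600 M | 0.120 M |  |
| zeta | 0.120 M | 0.360 M |  |
| epsilon | 0.120 M | 1.20 M | 15 min |

- theta run (time / min: [G] / M): 1.1: 0.0106; 3.5: 0.0235; 6.6: 0.0347; 10: 0.0420; 15: 0.0456
- delta run (time / min: [G] / M): 1.1: 0.0037; 3.5: 0.0095; 6.6: 0.0156; 10: 0.0199; 15: 0.0190
- zeta run (time / min: [G] / M): 1.1: 0.0140; 3.5: 0.0344; 6.6: 0.0527; 10: 0.0591; 15: 0.0661

(readings scatter by 0.001 M)

- order of the initial rate in [X], near the charge of the theta run, the rate being that where two percent of its Z are G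
- order of the initial rate in [Z], near the charge of the theta run, the rate being that where two percent of its Z are G (one fixed amount of G, the same in the runs compared)
- G in the epsilon run at 15 min, as a share of the Z charged

- Overall: Z + X -> G.
- Constant volume, constant temperature.
- What is held in complexes is read along with the free species.
- An order is taken over about fifteen percent of the charge, up and down.

- With the main step alone, Z + X → G, the epsilon run has Z far below X, so our first answer is 100 per cent of its Z. The theta run already speaks against this, with 38.0% of its Z as G at 15 min.

- We add one rival path that takes Z elsewhere at a pace that does not depend on X. In this reckoning, with X held near its charge, G and the rest of Z stand in a ratio that grows in proportion to X. This gives us our rule, a selectivity factor in plain form: the odds per X, meaning G at 15 min over the Z not found as G, divided by the X charged 3.41 M⁻¹, read here from the theta run.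

- The zeta run has twice the X of the theta run, and its own reading gives 3.41 M⁻¹, a check from a different reading. Carried to the epsilon run, the odds become 4.09, so the first answer falls to 80.3%.

- Last comes the pace. At 1.1 min, the zeta run reads 1.32 times the G of the theta run, less than the step in X, an order in X of about 0.401 as read over that wide step. The early G of these two runs thus rises by less than their X, and the epsilon run has 3.33 times the X of the zeta run, so we commit to 80.3% for the epsilon run and hold it as our high estimate.

- The forecast gives 0.56 for the order in X, 1.03 for the order in Z and 80% for the epsilon run. It lands near our share on different grounds, since it reads an equilibrium where we read a rival path: “The G curves flatten early, well short of the Z charged, so this looks like an equilibrium rather than simple second-order decay.”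

- The simulated flask runs by these steps:

    Z + X ⇌ G + E (0.9720 M⁻¹ min⁻¹, 0.1440 M⁻¹ min⁻¹)
    Z → Qe (0.1656 min⁻¹)
    Z + X ⇌ ZX, settled at all times (5.430 M⁻¹)

- The flask gives 0.69 for the order in X, above the forecast, 0.86 for the order in Z, below it, and 75.7% for the epsilon run, 4.6 percentage points under our share. The path from Z to Qe moves the readings by 12 times the scatter, as a root mean square. The epsilon result puts the odds per X at 2.60 M⁻¹ against the carried 3.41 M⁻¹. In the delta run, the carried 3.41 M⁻¹ gives 0.0174 M of G, while its reading at 15 min is 0.0190 M, a gap of 1.60 times the scatter.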